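Both aryl–prenyl bonds are traced back to oxygen. In the target, C8 of ring A sits para to O5 and C3' of ring B sits ortho to O4', so an O5-prenyl ether and an O4'-(1,1-dimethylallyl) ether on a protected (2R,3R)-aromadendrin can each pass their five-carbon unit to the correct carbon through six-membered [3,3] transition states, C6 serving only as a relay. A single heating with a trivalent europium catalyst should forge the C8–CH2 and C3'–CH2 bonds and release the 5- and 4'-hydroxyls. The substrate is the 3-O-TBS-7-O-TIPS diether; both stereocentres are bought with the dihydroflavonol and never touched. O4'-methylation and buffered fluoride desilylation finish the route.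

Key step: step 6

Assumption: (2R,3R)-aromadendrin is purchased as the enantiopure natural product, and its C2/C3 configuration is carried through unchanged.

Design remark: O7 carries a triisopropylsilyl group, because an aryl tert-butyldimethylsilyl ether para to the C4 carbonyl would be at risk under the amine base of the phenol alkylation that follows. The alkyne is semi-hydrogenated before the O5-prenyl ether is installed, so no second alkene is present. O5 is prenylated without base (Mitsunobu, prenol). Eu(fod)3 denotes europium tris(6,6,7,7,8,8,8-heptafluoro-2,2-dimethyloctane-3,5-dionate).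

Step 1
Reactants: 1 (2R,3R)-aromadendrin
Product: 2 (2R,3R)-3,5-dihydroxy-2-(4-hydroxyphenyl)-7-(triisopropylsilyloxy)chroman-4-one
Conditions: TIPSCl (1.05 equiv), Et3N (1.2 equiv), DMF, −20 °C to 0 °C
Reagents that add atoms: triisopropylsilyl chloride, CC(C)[Si](Cl)(C(C)C)C(C)C
Why: Regioselective O-silylation of a phenoxide: the 7-OH, para to the C4 carbonyl, is the most acidic hydroxyl of 1, so about one equivalent of amine base should give mainly the 7-phenoxide, while the 4'-OH, the chelated 5-OH and the secondary 3-OH stay protonated and unreactive towards the bulky chloride.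

Step 2
Reactants: 2 (2R,3R)-3,5-dihydroxy-2-(4-hydroxyphenyl)-7-(triisopropylsilyloxy)chroman-4-one; 3 3-chloro-3-methylbut-1-yne
Product: 4 (2R,3R)-3,5-dihydroxy-2-[4-(2-methylbut-3-yn-2-yloxy)phenyl]-7-(triisopropylsilyloxy)chroman-4-one
Conditions: 3 (1.3 equiv), DBU (1.3 equiv), CuCl2·2H2O (1 mol%), MeCN, 0 °C
Reagents that add atoms: none
Why: Copper-catalysed propargylic etherification of a phenol with a tertiary propargyl chloride should alkylate the only free non-chelated phenol (O4'), since the hydrogen-bonded 5-OH and the C3 alcohol are far less nucleophilic and the hindered aryl TIPS ether should hold at 0 °C.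

Step 3
Reactants: 4 (2R,3R)-3,5-dihydroxy-2-[4-(2-methylbut-3-yn-2-yloxy)phenyl]-7-(triisopropylsilyloxy)chroman-4-one
Product: 5 (2R,3R)-3-(tert-butyldimethylsilyloxy)-5-hydroxy-2-[4-(2-methylbut-3-yn-2-yloxy)phenyl]-7-(triisopropylsilyloxy)chroman-4-one
Conditions: TBSCl, imidazole, DMAP (cat.), DMF, rt to 40 °C
Reagents that add atoms: tert-butyldimethylsilyl chloride, CC(C)(C)[Si](C)(C)Cl
Why: Standard silylation of a secondary alcohol with TBSCl and imidazole, under which the chelated 5-OH of flavonoids is expected to remain free; the C3 configuration is retained because only the O–H bond reacts.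

Step 4
Reactants: 5 (2R,3R)-3-(tert-butyldimethylsilyloxy)-5-hydroxy-2-[4-(2-methylbut-3-yn-2-yloxy)phenyl]-7-(triisopropylsilyloxy)chroman-4-one
Product: 6 (2R,3R)-3-(tert-butyldimethylsilyloxy)-5-hydroxy-2-[4-(2-methylbut-3-en-2-yloxy)phenyl]-7-(triisopropylsilyloxy)chroman-4-one
Conditions: H2 (1 atm), Pd/CaCO3 poisoned with Pb(OAc)2 (Lindlar catalyst), quinoline, EtOAc, rt
Reagents that add atoms: none
Why: Lindlar semi-hydrogenation of the terminal alkyne should stop at the vinyl group with the poisoned catalyst and quinoline; no other C=C is present, and the ketone, the C2–O bond and the silyl ethers are inert under these conditions.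

Step 5
Reactants: 6 (2R,3R)-3-(tert-butyldimethylsilyloxy)-5-hydroxy-2-[4-(2-methylbut-3-en-2-yloxy)phenyl]-7-(triisopropylsilyloxy)chroman-4-one; 7 3-methylbut-2-en-1-ol (prenol)
Product: 8 (2R,3R)-3-(tert-butyldimethylsilyloxy)-2-[4-(2-methylbut-3-en-2-yloxy)phenyl]-5-(3-methylbut-2-enyloxy)-7-(triisopropylsilyloxy)chroman-4-one
Conditions: 7 (1.5 equiv), PPh3, DIAD, THF, 0 °C to rt
Reagents that add atoms: none
Why: Mitsunobu etherification, in which the chelated 5-OH (the only remaining OH) is the pronucleophile and prenol is displaced at its primary carbon as the alkoxyphosphonium salt; the base-free conditions, known for 5-O-prenylation of protected naringenin, should spare the flavanone from ring opening and epimerisation.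

Step 6
Reactants: 8 (2R,3R)-3-(tert-butyldimethylsilyloxy)-2-[4-(2-methylbut-3-en-2-yloxy)phenyl]-5-(3-methylbut-2-enyloxy)-7-(triisopropylsilyloxy)chroman-4-one
Product: 13 (2R,3R)-3-(tert-butyldimethylsilyloxy)-5-hydroxy-2-[4-hydroxy-3-(3-methylbut-2-enyl)phenyl]-8-(3-methylbut-2-enyl)-7-(triisopropylsilyloxy)chroman-4-one, via C6 reverse-prenyl dienone 9 (not isolated), via C8 prenyl dienone 10 (not isolated), via 8-prenyl 4'-O-tert-allyl ether 11 (not isolated), via ring B ortho-dienone 12 (not isolated)
Conditions: Eu(fod)3 (15 mol%), NaHCO3, PhCl, 85 °C, then 125 °C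
Reagents that add atoms: none
Why: Chelation of Eu(fod)3 between the C4 carbonyl and O5 activates the aryl prenyl ether for a [3,3] (Claisen) shift to C6, the only free ortho carbon (C4a is quaternary), giving dienone 9; a second [3,3] (Cope) shift of its 1,1-dimethylallyl group across C6–C7=C8 places a normal prenyl group on C8 (10), and tautomerisation restores ring A as the chelated 5-phenol 11. At the higher temperature the tertiary allyl aryl ether of ring B should undergo an ortho (aromatic) Claisen shift through a chair transition state to either of its two equivalent ortho carbons (12) and enolise to the 3'-prenyl 4'-phenol 13. Both events are known reaction types: the lanthanide-catalysed para-Claisen–Cope rearrangement of 5-O-prenyl flavanones and flavonols to their 8-prenyl isomers, and the aromatic Claisen rearrangement of aryl 1,1-dimethylallyl ethers to ortho-prenylphenols. No ring is closed and no stereocentre is created: the sp3 carbons at C6, C8 and C3' in 9, 10 and 12 are transient, and C2 and C3 take no part under these neutral, buffered conditions. The selectivity needed is C8 over C6 on ring A, that is, the Cope shift must outrun enolisation of 9; the metal held at O4/O5 should keep 9 in its keto form and lower the barrier of the second shift, and the bulky O7 silyl ether beside C6 should disfavour a reverse-prenyl group resting there while being unable to migrate itself. NaHCO3 scavenges adventitious acid so that the tertiary ether is not ionised and the new ortho-prenylphenol does not cyclise, and the two-temperature programme lets ring A react under catalysis before the ring B shift is driven thermally.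

Step 7
Reactants: 13 (2R,3R)-3-(tert-butyldimethylsilyloxy)-5-hydroxy-2-[4-hydroxy-3-(3-methylbut-2-enyl)phenyl]-8-(3-methylbut-2-enyl)-7-(triisopropylsilyloxy)chroman-4-one
Product: 14 (2R,3R)-3-(tert-butyldimethylsilyloxy)-5-hydroxy-2-[4-methoxy-3-(3-methylbut-2-enyl)phenyl]-8-(3-methylbut-2-enyl)-7-(triisopropylsilyloxy)chroman-4-one
Conditions: TMSCHN2 (2 M in hexanes), i-Pr2NEt, MeOH/MeCN, rt
Reagents that add atoms: trimethylsilyldiazomethane, C[Si](C)(C)C=[N+]=[N-]
Why: O-Methylation of a phenol by diazomethane released in situ from TMSCHN2 and methanol should take the free 4'-OH only, because the 5-OH locked in a hydrogen bond to the C4 carbonyl is far less reactive, and the near-neutral medium leaves the silyl ethers, the prenyl groups and C2/C3 untouched.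

Step 8
Reactants: 14 (2R,3R)-3-(tert-butyldimethylsilyloxy)-5-hydroxy-2-[4-methoxy-3-(3-methylbut-2-enyl)phenyl]-8-(3-methylbut-2-enyl)-7-(triisopropylsilyloxy)chroman-4-one
Product: 15 (2R,3R)-3,5,7-trihydroxy-2-[4-methoxy-3-(3-methylbut-2-enyl)phenyl]-8-(3-methylbut-2-enyl)chroman-4-one (CNP0233452.1)
Conditions: Bu4NF, AcOH (1:1), THF, 0 °C to rt
Reagents that add atoms: none
Why: Fluoride-mediated desilylation should cleave the aryl TIPS ether and the secondary TBS ether in one operation, and the acetic acid buffer keeps the medium close to neutral so that the base-sensitive trans-dihydroflavonol should not epimerise, ring-open or oxidise and the prenyl groups should not cyclise.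

Compound list
1 | (2R,3R)-aromadendrin, (2R,3R)-3,5,7-trihydroxy-2-(4-hydroxyphenyl)chroman-4-one | Oc1ccc([C@H]2Oc3cc(O)cc(O)c3C(=O)[C@@H]2O)cc1 | starting material
2 | (2R,3R)-3,5-dihydroxy-2-(4-hydroxyphenyl)-7-(triisopropylsilyloxy)chroman-4-one | Oc1ccc([C@H]2Oc3cc(O[Si](C(C)C)(C(C)C)C(C)C)cc(O)c3C(=O)[C@@H]2O)cc1 | intermediate
3 | 3-chloro-3-methylbut-1-yne | C#CC(C)(C)Cl | starting material
4 | (2R,3R)-3,5-dihydroxy-2-[4-(2-methylbut-3-yn-2-yloxy)phenyl]-7-(triisopropylsilyloxy)chroman-4-one | C#CC(C)(C)Oc1ccc([C@H]2Oc3cc(O[Si](C(C)C)(C(C)C)C(C)C)cc(O)c3C(=O)[C@@H]2O)cc1 | intermediate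
5 | (2R,3R)-3-(tert-butyldimethylsilyloxy)-5-hydroxy-2-[4-(2-methylbut-3-yn-2-yloxy)phenyl]-7-(triisopropylsilyloxy)chroman-4-one | C#CC(C)(C)Oc1ccc([C@H]2Oc3cc(O[Si](C(C)C)(C(C)C)C(C)C)cc(O)c3C(=O)[C@@H]2O[Si](C)(C)C(C)(C)C)cc1 | intermediate
6 | (2R,3R)-3-(tert-butyldimethylsilyloxy)-5-hydroxy-2-[4-(2-methylbut-3-en-2-yloxy)phenyl]-7-(triisopropylsilyloxy)chroman-4-one | C=CC(C)(C)Oc1ccc([C@H]2Oc3cc(O[Si](C(C)C)(C(C)C)C(C)C)cc(O)c3C(=O)[C@@H]2O[Si](C)(C)C(C)(C)C)cc1 | intermediate
7 | 3-methylbut-2-en-1-ol (prenol) | CC(C)=CCO | starting material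
8 | (2R,3R)-3-(tert-butyldimethylsilyloxy)-2-[4-(2-methylbut-3-en-2-yloxy)phenyl]-5-(3-methylbut-2-enyloxy)-7-(triisopropylsilyloxy)chroman-4-one | C=CC(C)(C)Oc1ccc([C@H]2Oc3cc(O[Si](C(C)C)(C(C)C)C(C)C)cc(OCC=C(C)C)c3C(=O)[C@@H]2O[Si](C)(C)C(C)(C)C)cc1 | intermediate
9 | C6 reverse-prenyl dienone, formed in the flask in step 6: (2R,3R)-3-(tert-butyldimethylsilyloxy)-6-(2-methylbut-3-en-2-yl)-2-[4-(2-methylbut-3-en-2-yloxy)phenyl]-7-(triisopropylsilyloxy)-2,3-dihydro-4H-chromene-4,5(6H)-dione, either configuration at C6 | C=CC(C)(C)Oc1ccc([C@H]2OC3=C(C(=O)[C@@H]2O[Si](C)(C)C(C)(C)C)C(=O)C(C(C)(C)C=C)C(O[Si](C(C)C)(C(C)C)C(C)C)=C3)cc1 | intermediate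
10 | C8 prenyl dienone, formed in the flask in step 6: (2R,3R)-3-(tert-butyldimethylsilyloxy)-8-(3-methylbut-2-enyl)-2-[4-(2-methylbut-3-en-2-yloxy)phenyl]-7-(triisopropylsilyloxy)-2,3-dihydro-4H-chromene-4,5(8H)-dione, either configuration at C8 | C=CC(C)(C)Oc1ccc([C@H]2OC3=C(C(=O)[C@@H]2O[Si](C)(C)C(C)(C)C)C(=O)C=C(O[Si](C(C)C)(C(C)C)C(C)C)C3CC=C(C)C)cc1 | intermediate
11 | 8-prenyl 4'-O-tert-allyl ether, formed in the flask in step 6: (2R,3R)-3-(tert-butyldimethylsilyloxy)-5-hydroxy-2-[4-(2-methylbut-3-en-2-yloxy)phenyl]-8-(3-methylbut-2-enyl)-7-(triisopropylsilyloxy)chroman-4-one | C=CC(C)(C)Oc1ccc([C@H]2Oc3c(CC=C(C)C)c(O[Si](C(C)C)(C(C)C)C(C)C)cc(O)c3C(=O)[C@@H]2O[Si](C)(C)C(C)(C)C)cc1 | intermediate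
12 | ring B ortho-dienone, formed in the flask in step 6: 6-(3-methylbut-2-enyl)-4-[(2R,3R)-3-(tert-butyldimethylsilyloxy)-5-hydroxy-8-(3-methylbut-2-enyl)-4-oxo-7-(triisopropylsilyloxy)chroman-2-yl]cyclohexa-2,4-dien-1-one, either configuration at the sp3 ring carbon | O=C1C=CC([C@H]2Oc3c(CC=C(C)C)c(O[Si](C(C)C)(C(C)C)C(C)C)cc(O)c3C(=O)[C@@H]2O[Si](C)(C)C(C)(C)C)=CC1CC=C(C)C | intermediate
13 | (2R,3R)-3-(tert-butyldimethylsilyloxy)-5-hydroxy-2-[4-hydroxy-3-(3-methylbut-2-enyl)phenyl]-8-(3-methylbut-2-enyl)-7-(triisopropylsilyloxy)chroman-4-one | Oc1ccc([C@H]2Oc3c(CC=C(C)C)c(O[Si](C(C)C)(C(C)C)C(C)C)cc(O)c3C(=O)[C@@H]2O[Si](C)(C)C(C)(C)C)cc1CC=C(C)C | intermediate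
14 | (2R,3R)-3-(tert-butyldimethylsilyloxy)-5-hydroxy-2-[4-methoxy-3-(3-methylbut-2-enyl)phenyl]-8-(3-methylbut-2-enyl)-7-(triisopropylsilyloxy)chroman-4-one | COc1ccc([C@H]2Oc3c(CC=C(C)C)c(O[Si](C(C)C)(C(C)C)C(C)C)cc(O)c3C(=O)[C@@H]2O[Si](C)(C)C(C)(C)C)cc1CC=C(C)C | intermediate
15 | (2R,3R)-3,5,7-trihydroxy-2-[4-methoxy-3-(3-methylbut-2-enyl)phenyl]-8-(3-methylbut-2-enyl)chroman-4-one (CNP0233452.1) | COc1ccc([C@H]2Oc3c(CC=C(C)C)c(O)cc(O)c3C(=O)[C@@H]2O)cc1CC=C(C)C | target

Total step count: 8. Longest linear sequence: 8 steps (1 to 15).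

Steps most likely to fail

Step 6. Three processes could erode it. The C6 dienone may enolise before the Cope shift, which would fix the five-carbon unit at C6 as a reverse-prenyl group. The Lewis acid may ionise the tertiary allyl ether, so that the ring B unit is lost. The freshly formed ortho-prenylphenol may cyclise onto its alkene under acid. The fallback separates the two shifts and reverses their order, so that the europium-catalysed step runs on a substrate with no acid-labile ether and no free ortho-prenylphenol. It sets out from 6 and comes back at 14. Compound 6 would be heated without Lewis acid (PhCl, 125 °C), giving by thermal aromatic Claisen rearrangement (2R,3R)-3-(tert-butyldimethylsilyloxy)-5-hydroxy-2-[4-hydroxy-3-(3-methylbut-2-enyl)phenyl]-7-(triisopropylsilyloxy)chroman-4-one F1. Methylation of its 4'-OH with TMSCHN2 in MeOH/MeCN, the chelated 5-OH staying free, would give (2R,3R)-3-(tert-butyldimethylsilyloxy)-5-hydroxy-2-[4-methoxy-3-(3-methylbut-2-enyl)phenyl]-7-(triisopropylsilyloxy)chroman-4-one F2. Mitsunobu etherification of O5 with 7 (PPh3, DIAD, THF) would give (2R,3R)-3-(tert-butyldimethylsilyloxy)-2-[4-methoxy-3-(3-methylbut-2-enyl)phenyl]-5-(3-methylbut-2-enyloxy)-7-(triisopropylsilyloxy)chroman-4-one F3. A single para-Claisen–Cope rearrangement of F3 (Eu(fod)3, NaHCO3, PhCl, 85 °C) should then deliver 14, from which step 8 follows unchanged.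

Step 2. Under the amidine base the TIPS group may be transferred from O7 to the 4'-phenoxide, some alkylation may occur at O5, and C2 may epimerise through reversible opening of ring C via the para-quinone methide once the 4'-phenoxide exists. The fallback replaces base-mediated propargylation and later semi-hydrogenation by a base-free decarboxylative O-allylation (Tsuji–Trost type) with zerovalent palladium. It sets out from 2 and comes back at 6, bypassing 4, 5 and the hydrogenation. 2-Methylbut-3-en-2-ol would be converted with n-BuLi and Boc2O in THF into tert-butyl 2-methylbut-3-en-2-yl carbonate F4. Treating 2 with F4 and Pd(PPh3)4 in THF at 0 °C should give, by kinetic attack of the phenoxide at the more substituted allyl terminus, (2R,3R)-3,5-dihydroxy-2-[4-(2-methylbut-3-en-2-yloxy)phenyl]-7-(triisopropylsilyloxy)chroman-4-one F5. Silylation of its 3-OH (TBSCl, imidazole, DMF) would give 6.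

Step 5. Conversion may stall because the 5-OH is tied to the C4 carbonyl by a hydrogen bond and is sterically shielded, and the activated prenol may be captured in the SN2' sense to give the tertiary ether. The fallback is a Williamson alkylation of the 5-phenoxide: 6 with prenyl bromide and K2CO3 in acetone at 50 °C should give 8 directly. It sets out from 6 and comes back at 8 and makes no new compound, F0.

Further compounds
F1 | step 6 | (2R,3R)-3-(tert-butyldimethylsilyloxy)-5-hydroxy-2-[4-hydroxy-3-(3-methylbut-2-enyl)phenyl]-7-(triisopropylsilyloxy)chroman-4-one | Oc1ccc([C@H]2Oc3cc(O[Si](C(C)C)(C(C)C)C(C)C)cc(O)c3C(=O)[C@@H]2O[Si](C)(C)C(C)(C)C)cc1CC=C(C)C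
F2 | step 6 | (2R,3R)-3-(tert-butyldimethylsilyloxy)-5-hydroxy-2-[4-methoxy-3-(3-methylbut-2-enyl)phenyl]-7-(triisopropylsilyloxy)chroman-4-one | COc1ccc([C@H]2Oc3cc(O[Si](C(C)C)(C(C)C)C(C)C)cc(O)c3C(=O)[C@@H]2O[Si](C)(C)C(C)(C)C)cc1CC=C(C)C
F3 | step 6 | (2R,3R)-3-(tert-butyldimethylsilyloxy)-2-[4-methoxy-3-(3-methylbut-2-enyl)phenyl]-5-(3-methylbut-2-enyloxy)-7-(triisopropylsilyloxy)chroman-4-one | COc1ccc([C@H]2Oc3cc(O[Si](C(C)C)(C(C)C)C(C)C)cc(OCC=C(C)C)c3C(=O)[C@@H]2O[Si](C)(C)C(C)(C)C)cc1CC=C(C)C
F4 | step 2 | tert-butyl 2-methylbut-3-en-2-yl carbonate | C=CC(C)(C)OC(=O)OC(C)(C)C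
F5 | step 2 | (2R,3R)-3,5-dihydroxy-2-[4-(2-methylbut-3-en-2-yloxy)phenyl]-7-(triisopropylsilyloxy)chroman-4-one | C=CC(C)(C)Oc1ccc([C@H]2Oc3cc(O[Si](C(C)C)(C(C)C)C(C)C)cc(O)c3C(=O)[C@@H]2O)cc1
F0 | step 5 | none | none
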